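**Retrosynthetic overview**
1. Target 23 ⇐ tetra-MOM flavanone 22 (acidic MOM removal last) ⇐ chromone 18 + arylboronic acid 21 by Pd/PyOx asymmetric conjugate arylation (sets C2; ring B arrives last).
2. 18 ⇐ 6-iodochromone 17 + (S)-3,7-dimethylocta-1,6-diene 8 by Heck coupling (C6–C1'' bond, E-alkene).
3. 8 ⇐ homoprenyl boronate 3 by two consecutive 1,2-shifts from boron to carbon: lithiation–borylation (sets the side-chain stereocentre), then Zweifel vinylation (retention).
4. 17 ⇐ iodophenol 13 + 3-ethoxyacryloyl chloride 14 by a new one-pot ortho-acylation/annulation; 13 ⇐ resorcinol bis-MOM ether 9 by ortho-lithiation/iodination and C–H borylation/oxidation.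
5. Ring order: A (from 9) → C (step 6) → B attached (step 9); 21 ⇐ catechol bis-MOM ether 19 by C–H borylation.

Assumption: 1,3- and 1,2-bis(methoxymethoxy)benzene (MOM-protected resorcinol and catechol) are bought as such; otherwise each is one MOMCl/i-Pr2NEt step from the diol.

Step 1
Reactants: 1 5-bromo-2-methylpent-2-ene
Product: 3 4,4,5,5-tetramethyl-2-(4-methylpent-3-en-1-yl)-1,3,2-dioxaborolane, via (4-methylpent-3-en-1-yl)magnesium bromide 2 (not isolated)
Conditions: Mg, THF, 40 °C; i-PrOBpin, –78 °C → rt; aq. NH4Cl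
Reagents that add atoms: 2-isopropoxy-4,4,5,5-tetramethyl-1,3,2-dioxaborolane (CC(C)OB1OC(C)(C)C(C)(C)O1); magnesium ([Mg]; only in 2)
Why: Grignard formation followed by borylation with an alkoxyboronate (isopropoxide displaced at boron) is a standard route to primary alkyl pinacol boronates, and the trisubstituted alkene is inert.

Step 2
Reactants: 3 4,4,5,5-tetramethyl-2-(4-methylpent-3-en-1-yl)-1,3,2-dioxaborolane
Product: 5 4,4,5,5-tetramethyl-2-[(2S)-6-methylhept-5-en-2-yl]-1,3,2-dioxaborolane, via lithium boronate ate complex 4 (not isolated)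
Conditions: ethyl 2,4,6-triisopropylbenzoate (1.3 equiv), (+)-sparteine (1.3 equiv), s-BuLi (1.25 equiv), Et2O, –78 °C, 5 h; 3 (1.0 equiv), –78 °C, 1 h; then 35 °C, 12 h; aq. NH4Cl
Reagents that add atoms: ethyl 2,4,6-triisopropylbenzoate (CCOC(=O)c1c(C(C)C)cc(C(C)C)cc1C(C)C); sec-butyllithium (CCC(C)[Li]; Li only in 4)
Why: Lithiation–borylation (stereospecific 1,2-metallate rearrangement): s-BuLi/(+)-sparteine gives the configurationally stable (R)-α-lithio ester, which is borylated with retention to 4, and the homoprenyl group then shifts from boron to carbon anti to the departing carboxylate (inversion), which fixes the (S) centre (typically ≥ 95:5 er).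

Step 3
Reactants: 5 4,4,5,5-tetramethyl-2-[(2S)-6-methylhept-5-en-2-yl]-1,3,2-dioxaborolane
Product: 8 (3S)-3,7-dimethylocta-1,6-diene, via vinyl boronate ate complex 6 (not isolated), via β-iodoalkyl boronate 7 (not isolated)
Conditions: CH2=CHMgBr (2 equiv), THF/DMSO 1:1, 0 °C → rt; I2 (2 equiv), MeOH, –78 °C; NaOMe (4 equiv), –78 °C → rt; distil
Reagents that add atoms: vinylmagnesium bromide (C=C[Mg]Br); iodine (II; only in 7)
Why: Zweifel olefination: iodonium activation of the vinyl group in 6 triggers a 1,2-shift of the secondary alkyl group from boron to carbon with retention of configuration, and methoxide-induced anti β-elimination of boron and iodide from 7 releases the terminal alkene without touching the stereocentre.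

Step 4
Reactants: 9 1,3-bis(methoxymethoxy)benzene
Product: 11 2-iodo-1,3-bis(methoxymethoxy)benzene, via 2-lithio arene 10 (not isolated)
Conditions: n-BuLi (1.1 equiv), THF, 0 °C → rt, 1 h; I2, –78 °C → rt
Reagents that add atoms: iodine (II); n-butyllithium (CCCC[Li]; Li only in 10)
Why: Directed ortho-metalation: the two MOM ethers together direct lithiation to the carbon between them (the future C6), and the iodine quench marks that position while the ring is still symmetric.

Step 5
Reactants: 11 2-iodo-1,3-bis(methoxymethoxy)benzene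
Product: 13 4-iodo-3,5-bis(methoxymethoxy)phenol, via aryl pinacol boronate 12 (not isolated)
Conditions: [Ir(OMe)(cod)]2 (1.5 mol%), dtbpy (3 mol%), B2pin2 (1.0 equiv), THF, 80 °C; then 30% H2O2, 2 M NaOH, 0 °C
Reagents that add atoms: hydrogen peroxide (OO); bis(pinacolato)diboron (CC1(C)OB(OC1(C)C)B1OC(C)(C)C(C)(C)O1; Bpin only in 12)
Why: Iridium-catalysed C–H borylation is sterically controlled and takes the only C–H without an ortho substituent (para to iodine; aryl iodides are tolerated), and basic peroxide oxidation of the C–B bond gives the phenol oxygen that becomes O1.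

Step 6
Reactants: 13 4-iodo-3,5-bis(methoxymethoxy)phenol; 14 (E)-3-ethoxyprop-2-enoyl chloride
Product: 17 6-iodo-5,7-bis(methoxymethoxy)-4H-chromen-4-one, via bromomagnesium phenoxide 15 (not isolated), via β-ethoxyvinyl ketone 16 (not isolated)
Conditions: EtMgBr (1.0 equiv), Et2O, 0 °C; switch to toluene; 14 (1.1 equiv), rt, 12 h; then AcOH, 50 °C
Reagents that add atoms: ethylmagnesium bromide (CC[Mg]Br; MgBr only in 15)
Why: Proposed new method: the bromomagnesium phenoxide 15 should be C-acylated at its own ortho carbon through a six-membered magnesium-chelated transition state (closest known reactions: the ortho-selective C-acylation of bromomagnesium phenoxides by α,β-unsaturated acid chlorides to 2'-hydroxychalcones, and Friedel–Crafts chromone syntheses through β-chlorovinyl ketones); with a β-alkoxyacryloyl chloride the product 16 is a vinylogous ester whose phenol adds 6-endo to the β-carbon and expels ethanol, as enaminones do in the standard chromone synthesis, so ring C closes in one pot without the Lewis or strong protic acids that MOM ethers do not survive, and since both ortho positions of 13 are equivalent only one regioisomer can form.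

Step 7
Reactants: 17 6-iodo-5,7-bis(methoxymethoxy)-4H-chromen-4-one; 8 (3S)-3,7-dimethylocta-1,6-diene
Product: 18 6-[(1E,3S)-3,7-dimethylocta-1,6-dien-1-yl]-5,7-bis(methoxymethoxy)-4H-chromen-4-one
Conditions: Pd(OAc)2 (5 mol%), n-Bu4NCl (1 equiv), NaHCO3 (2.5 equiv), 8 (1.3 equiv), DMF, 80 °C
Reagents that add atoms: none
Why: Mizoroki–Heck reaction (Jeffery conditions): aryl-palladium adds to the terminal carbon and syn β-hydride elimination of a benzylic hydrogen, preferred over the hindered tertiary allylic one, gives the conjugated (E)-alkene, as is known for 6- and 8-iodo-5,7-dialkoxy flavonoids with terminal alkenes, so (3S) is carried through.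

Step 8
Reactants: 19 1,2-bis(methoxymethoxy)benzene
Product: 21 [3,4-bis(methoxymethoxy)phenyl]boronic acid, via aryl pinacol boronate 20 (not isolated)
Conditions: [Ir(OMe)(cod)]2 (1 mol%), dtbpy (2 mol%), B2pin2 (1.0 equiv), THF, 80 °C; then NaIO4, NH4OAc, acetone/H2O, rt
Reagents that add atoms: bis(pinacolato)diboron (CC1(C)OB(OC1(C)C)B1OC(C)(C)C(C)(C)O1); water (O)
Why: Sterically controlled iridium-catalysed C–H borylation of a 1,2-disubstituted benzene goes only to C4, and buffered periodate cleavage of the pinacol ester gives the free boronic acid without harming the MOM ethers.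

Step 9
Reactants: 18 6-[(1E,3S)-3,7-dimethylocta-1,6-dien-1-yl]-5,7-bis(methoxymethoxy)-4H-chromen-4-one; 21 [3,4-bis(methoxymethoxy)phenyl]boronic acid
Product: 22 (2S)-2-[3,4-bis(methoxymethoxy)phenyl]-6-[(1E,3S)-3,7-dimethylocta-1,6-dien-1-yl]-5,7-bis(methoxymethoxy)-2,3-dihydro-4H-chromen-4-one
Conditions: Pd(OCOCF3)2 (7 mol%), (R)-t-BuPyOx (8 mol%), NH4PF6 (30 mol%), H2O (5 equiv), 21 (2 equiv), ClCH2CH2Cl, 60 °C
Reagents that add atoms: none
Why: Pd(II)/pyridine-oxazoline-catalysed asymmetric conjugate addition of an arylboronic acid to a chromone: the cationic aryl-Pd(II) complex inserts the C2=C3 bond with ligand-controlled delivery of aryl to the C2 Re face (ligand antipode chosen by analogy with the cyclic-enone model, to be confirmed on 17) and the palladium enolate is protonated, so (2S) is set by the catalyst regardless of the remote (3''S) centre and no base is present to open the flavanone.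

Step 10
Reactants: 22 (2S)-2-[3,4-bis(methoxymethoxy)phenyl]-6-[(1E,3S)-3,7-dimethylocta-1,6-dien-1-yl]-5,7-bis(methoxymethoxy)-2,3-dihydro-4H-chromen-4-one
Product: 23 (2S)-2-(3,4-dihydroxyphenyl)-6-[(1E,3S)-3,7-dimethylocta-1,6-dien-1-yl]-5,7-dihydroxy-2,3-dihydro-4H-chromen-4-one (CNP0230070.1)
Conditions: 3 M aq. HCl/MeOH (1:5), 40 °C
Reagents that add atoms: none
Why: Acid-catalysed acetal exchange (MOM cleavage) of four aryl MOM ethers in methanol, the usual last step for prenylated flavanones; the mild acid does not enolise C3 (C2 stays S) and should leave the trisubstituted and styrenyl alkenes alone at 40 °C.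

**Compound list**
1 | 5-bromo-2-methylpent-2-ene | CC(C)=CCCBr | starting material
2 | (4-methylpent-3-en-1-yl)magnesium bromide | CC(C)=CCC[Mg]Br | intermediate
3 | 4,4,5,5-tetramethyl-2-(4-methylpent-3-en-1-yl)-1,3,2-dioxaborolane | CC(C)=CCCB1OC(C)(C)C(C)(C)O1 | intermediate
4 | lithium (4-methylpent-3-en-1-yl)(pinacolato)[(1R)-1-(2,4,6-triisopropylbenzoyloxy)ethyl]borate | CC(C)=CCC[B-]1(OC(C)(C)C(C)(C)O1)[C@H](C)OC(=O)c1c(C(C)C)cc(C(C)C)cc1C(C)C.[Li+] | intermediate
5 | 4,4,5,5-tetramethyl-2-[(2S)-6-methylhept-5-en-2-yl]-1,3,2-dioxaborolane | CC(C)=CCC[C@H](C)B1OC(C)(C)C(C)(C)O1 | intermediate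
6 | bromomagnesium ethenyl[(2S)-6-methylhept-5-en-2-yl](pinacolato)borate | C=C[B-]1(OC(C)(C)C(C)(C)O1)[C@@H](C)CCC=C(C)C.[Mg+]Br | intermediate
7 | 2-[(3S)-1-iodo-3,7-dimethyloct-6-en-2-yl]-4,4,5,5-tetramethyl-1,3,2-dioxaborolane (C2 epimers) | CC(C)=CCC[C@H](C)C(CI)B1OC(C)(C)C(C)(C)O1 | intermediate
8 | (3S)-3,7-dimethylocta-1,6-diene | CC(C)=CCC[C@H](C)C=C | intermediate
9 | 1,3-bis(methoxymethoxy)benzene | COCOc1cccc(OCOC)c1 | starting material
10 | [2,6-bis(methoxymethoxy)phenyl]lithium | [Li]c1c(OCOC)cccc1OCOC | intermediate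
11 | 2-iodo-1,3-bis(methoxymethoxy)benzene | COCOc1cccc(OCOC)c1I | intermediate
12 | 2-[4-iodo-3,5-bis(methoxymethoxy)phenyl]-4,4,5,5-tetramethyl-1,3,2-dioxaborolane | COCOc1cc(B2OC(C)(C)C(C)(C)O2)cc(OCOC)c1I | intermediate
13 | 4-iodo-3,5-bis(methoxymethoxy)phenol | COCOc1cc(O)cc(OCOC)c1I | intermediate
14 | (E)-3-ethoxyprop-2-enoyl chloride | CCO/C=C/C(=O)Cl | starting material
15 | bromomagnesium 4-iodo-3,5-bis(methoxymethoxy)phenoxide | COCOc1cc(O[Mg]Br)cc(OCOC)c1I | intermediate
16 | (E)-3-ethoxy-1-[2-hydroxy-5-iodo-4,6-bis(methoxymethoxy)phenyl]prop-2-en-1-one | CCO/C=C/C(=O)c1c(O)cc(OCOC)c(I)c1OCOC | intermediate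
17 | 6-iodo-5,7-bis(methoxymethoxy)-4H-chromen-4-one | COCOc1cc2occc(=O)c2c(OCOC)c1I | intermediate
18 | 6-[(1E,3S)-3,7-dimethylocta-1,6-dien-1-yl]-5,7-bis(methoxymethoxy)-4H-chromen-4-one | CC(C)=CCC[C@H](C)/C=C/c1c(OCOC)cc2occc(=O)c2c1OCOC | intermediate
19 | 1,2-bis(methoxymethoxy)benzene | COCOc1ccccc1OCOC | starting material
20 | 2-[3,4-bis(methoxymethoxy)phenyl]-4,4,5,5-tetramethyl-1,3,2-dioxaborolane | COCOc1ccc(B2OC(C)(C)C(C)(C)O2)cc1OCOC | intermediate
21 | [3,4-bis(methoxymethoxy)phenyl]boronic acid | COCOc1ccc(B(O)O)cc1OCOC | intermediate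
22 | (2S)-2-[3,4-bis(methoxymethoxy)phenyl]-6-[(1E,3S)-3,7-dimethylocta-1,6-dien-1-yl]-5,7-bis(methoxymethoxy)-2,3-dihydro-4H-chromen-4-one | CC(C)=CCC[C@H](C)/C=C/c1c(OCOC)cc2c(c1OCOC)C(=O)C[C@@H](c1ccc(OCOC)c(OCOC)c1)O2 | intermediate
23 | (2S)-2-(3,4-dihydroxyphenyl)-6-[(1E,3S)-3,7-dimethylocta-1,6-dien-1-yl]-5,7-dihydroxy-2,3-dihydro-4H-chromen-4-one | CC(C)=CCC[C@H](C)/C=C/c1c(O)cc2c(c1O)C(=O)C[C@@H](c1ccc(O)c(O)c1)O2 | target

**Totals**
Total steps: 10. Longest linear sequence: 6 steps (1 → 2 → 3 → 7 → 9 → 10, or 4 → 5 → 6 → 7 → 9 → 10).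

**Three steps most likely to fail**

Step 6 (the proposed new annulation). O-acylation or incomplete ring closure may win. The fallback is known chemistry and sets out from 13: its bromomagnesium phenoxide is C-acylated with acetyl chloride (toluene, rt) to 1-[2-hydroxy-5-iodo-4,6-bis(methoxymethoxy)phenyl]ethan-1-one F1. DMF-DMA (90 °C) converts this to the enaminone (E)-3-(dimethylamino)-1-[2-hydroxy-5-iodo-4,6-bis(methoxymethoxy)phenyl]prop-2-en-1-one F2. Silica gel or AcOH in CH2Cl2 then closes F2, with loss of dimethylamine, and the route is rejoined at 17. This costs one extra step.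

Step 7 (Heck). Double-bond migration into the chain, erosion at C3'' through Pd–H re-addition, or slow reaction of the di-ortho-substituted iodide are the risks. The fallback is a Suzuki union that sets out from 5. A Zweifel-type alkynylation (α-lithiated vinyl carbamate, then I2/MeOH, then LDA) gives (3S)-3,7-dimethyloct-6-en-1-yne F3 with retention. Zirconium-catalysed hydroboration (HBpin, Cp2ZrHCl cat.) gives 2-[(1E,3S)-3,7-dimethylocta-1,6-dien-1-yl]-4,4,5,5-tetramethyl-1,3,2-dioxaborolane F4. Suzuki–Miyaura coupling of F4 with 17 (Pd(OAc)2/SPhos, K3PO4, toluene/H2O, 60 °C) rejoins the route at 18. The alkene geometry then comes from syn-hydroboration, and the coupling has no Pd–H that could move along the chain.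

Step 9 (asymmetric conjugate arylation). The side-chain alkenes may divert the cationic aryl-Pd(II) catalyst (oxidative Heck), or the ee may be low on this crowded chromone. The fallback sets C2 before the side chain is attached and sets out from 17: the same Pd/(R)-t-BuPyOx arylation with 21 on the simpler iodochromone gives (2S)-2-[3,4-bis(methoxymethoxy)phenyl]-6-iodo-5,7-bis(methoxymethoxy)-2,3-dihydro-4H-chromen-4-one F5. Heck coupling of F5 with 8 (Pd(OAc)2, P(o-tol)3, Ag2CO3, DMF, 70 °C; insoluble Ag2CO3 as the only base, to keep the flavanone closed) rejoins the route at 22.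

**Further compounds**
F1 | step 6 | 1-[2-hydroxy-5-iodo-4,6-bis(methoxymethoxy)phenyl]ethan-1-one | CC(=O)c1c(O)cc(OCOC)c(I)c1OCOC
F2 | step 6 | (E)-3-(dimethylamino)-1-[2-hydroxy-5-iodo-4,6-bis(methoxymethoxy)phenyl]prop-2-en-1-one | CN(C)/C=C/C(=O)c1c(O)cc(OCOC)c(I)c1OCOC
F3 | step 7 | (3S)-3,7-dimethyloct-6-en-1-yne | CC(C)=CCC[C@H](C)C#C
F4 | step 7 | 2-[(1E,3S)-3,7-dimethylocta-1,6-dien-1-yl]-4,4,5,5-tetramethyl-1,3,2-dioxaborolane | CC(C)=CCC[C@H](C)/C=C/B1OC(C)(C)C(C)(C)O1
F5 | step 9 | (2S)-2-[3,4-bis(methoxymethoxy)phenyl]-6-iodo-5,7-bis(methoxymethoxy)-2,3-dihydro-4H-chromen-4-one | COCOc1cc2c(c(OCOC)c1I)C(=O)C[C@@H](c1ccc(OCOC)c(OCOC)c1)O2
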